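**Retrosynthetic overview**
1. The seven-membered ring is closed last, by ring-closing metathesis at C8=C9 of diene 12.
2. Diene 12 comes from cyclopentane aldehyde 8 by methallylation at C6, anisoylation of the C6 hydroxyl and vinylation of the unmasked C10 aldehyde.
3. Aldehyde 8 comes from bicyclic β-lactone 6, which already carries C1, C4 and C5 with the tertiary C4–O in place.
4. Lactone 6 is made first, from enal 4 and vinyl ketone 5 by a chiral carbene homoenolate annulation: the C1–C2 bond joins the β-carbons of two acceptors, then aldol closure (C4–C5) and lactonisation form the five-membered ring.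
5. Enal 4 comes from commercial ethyl (E)-3-methyl-4-oxobut-2-enoate 1 by acetalisation and redox adjustment.

Atom labels C1–C10 follow daucane numbering (C1 quaternary methyl carbon, C4 isopropyl carbinol, C5 ring-fusion CH, C6 ester carbinol, C10 free carbinol).
Assumption: compounds 1 and 5 are bought, and the enantiomer of the triazolium catalyst that furnishes lactone 6 is the one used in step 4; both antipodes are commercial.

**Step 1**
Reactants: 1 ethyl (E)-3-methyl-4-oxobut-2-enoate
Product: 2 ethyl (E)-4,4-diethoxy-3-methylbut-2-enoate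
Conditions: HC(OEt)3, EtOH, cat. p-TsOH·H2O, 23 °C
Reagents that add atoms: triethyl orthoformate, CCOC(OCC)OCC
Why: Acid-catalysed acetalisation with an orthoester masks the future C10 aldehyde without touching the E-alkene, and ethanol as solvent avoids ester exchange.

**Step 2**
Reactants: 2 ethyl (E)-4,4-diethoxy-3-methylbut-2-enoate
Product: 3 (E)-4,4-diethoxy-3-methylbut-2-en-1-ol
Conditions: iBu2AlH (2.3 equiv), CH2Cl2, −78 → 0 °C; aq. potassium sodium tartrate work-up
Reagents that add atoms: none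
Why: iBu2AlH reduces the enoate cleanly in the 1,2-sense to the allylic alcohol, and the acetal is inert to hydride and to the neutral work-up.

**Step 3**
Reactants: 3 (E)-4,4-diethoxy-3-methylbut-2-en-1-ol
Product: 4 (E)-4,4-diethoxy-3-methylbut-2-enal
Conditions: activated MnO2 (15 equiv), CH2Cl2, 23 °C
Reagents that add atoms: none
Why: Allylic oxidation with MnO2 stops at the enal and keeps the E geometry and the acetal.

**Step 4**
Reactants: 4 (E)-4,4-diethoxy-3-methylbut-2-enal; 5 4-methylpent-1-en-3-one (isopropyl vinyl ketone)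
Product: 6 (1R,2S,5R)-2-(diethoxymethyl)-2-methyl-5-(propan-2-yl)-6-oxabicyclo[3.2.0]heptan-7-one
Conditions: cis-5a,10b-dihydro-2-(2,4,6-trimethylphenyl)-4H,6H-indeno[2,1-b][1,2,4]triazolo[4,3-d][1,4]oxazinium chloride (15 mol %, the enantiomer that leads to the 1R,2S,5R lactone), DBU (20 mol %), THF, 0 → 23 °C, 5 (1.5 equiv) added over 8 h by syringe pump
Reagents that add atoms: none
Why: Proposed new method: the carbene adds to the aldehyde of 4 to give a Breslow intermediate that is nucleophilic at C1 (homoenolate), conjugate addition to the CH2 terminus of 5 forms the C1–C2 bond and the quaternary centre on the face set by the aminoindanol catalyst, the derived azolium enolate closes C5–C4 by aldol onto the isopropyl ketone with the acyl azolium anti to the bulkier diethoxymethyl group, and only the cis alkoxide can lactonise and release the carbene, so C1, C5 and C4 are set together; the closest known reaction type is the carbene-catalysed homoenolate annulation of enals with enones to cyclopentane-fused β-lactones, here extended to a β,β-disubstituted enal and a β-unsubstituted alkyl vinyl ketone.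

**Step 5**
Reactants: 6 (1R,2S,5R)-2-(diethoxymethyl)-2-methyl-5-(propan-2-yl)-6-oxabicyclo[3.2.0]heptan-7-one
Product: 7 (1R,2S,3S)-3-(diethoxymethyl)-2-(hydroxymethyl)-3-methyl-1-(propan-2-yl)cyclopentan-1-ol
Conditions: LiAlH4, THF, 0 °C
Reagents that add atoms: none
Why: Hydride reduction of the strained β-lactone at the acyl carbon gives the primary C6 alcohol and frees the tertiary C4 hydroxyl with no stereocentre touched.

**Step 6**
Reactants: 7 (1R,2S,3S)-3-(diethoxymethyl)-2-(hydroxymethyl)-3-methyl-1-(propan-2-yl)cyclopentan-1-ol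
Product: 8 (1R,2S,5R)-2-(diethoxymethyl)-5-hydroxy-2-methyl-5-(propan-2-yl)cyclopentane-1-carbaldehyde
Conditions: TEMPO (10 mol %), PhI(OAc)2 (1.2 equiv), CH2Cl2, 23 °C; crude used directly
Reagents that add atoms: none
Why: Oxoammonium (TEMPO) oxidation takes the primary alcohol to the aldehyde under non-basic conditions, so the β-hydroxy aldehyde neither retro-aldolises nor epimerises at C5, and the tertiary alcohol cannot be oxidised.

**Step 7**
Reactants: 8 (1R,2S,5R)-2-(diethoxymethyl)-5-hydroxy-2-methyl-5-(propan-2-yl)cyclopentane-1-carbaldehyde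
Product: 9 (1R,2S,3S)-3-(diethoxymethyl)-2-[(1S)-1-hydroxy-3-methylbut-3-en-1-yl]-3-methyl-1-(propan-2-yl)cyclopentan-1-ol
Conditions: (−)-Ipc2BOMe (2.6 equiv), CH2=C(CH3)CH2MgCl (2.5 equiv), Et2O, 0 → 23 °C; then 8, −78 °C; oxidative work-up NaOH, H2O2
Reagents that add atoms: methallylmagnesium chloride, C=C(C)C[Mg]Cl
Why: Brown asymmetric methallylboration through a chair transition state adds to the Si face of the aldehyde and gives (6S), the same face the substrate prefers because the rear face is blocked by the cis C1 methyl group.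

**Step 8**
Reactants: 9 (1R,2S,3S)-3-(diethoxymethyl)-2-[(1S)-1-hydroxy-3-methylbut-3-en-1-yl]-3-methyl-1-(propan-2-yl)cyclopentan-1-ol
Product: 11 (1S)-1-[(1S,2S,5R)-2-formyl-5-hydroxy-2-methyl-5-(propan-2-yl)cyclopentyl]-3-methylbut-3-en-1-yl 4-methoxybenzoate, via acetal ester 10 (not isolated)
Conditions: 4-MeOC6H4COCl (1.5 equiv), Et3N (3 equiv), DMAP (0.2 equiv), CH2Cl2, 0 → 40 °C; then THF, 2 M aq. HCl, 23 °C
Reagents that add atoms: 4-methoxybenzoyl chloride, COc1ccc(cc1)C(Cl)=O; water, O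
Why: DMAP-catalysed acylation takes only the secondary C6 hydroxyl (the tertiary C4 hydroxyl is inert), and dilute aqueous acid then hydrolyses the diethyl acetal to the C10 aldehyde, which cannot form a lactol because the C4 hydroxyl is trans to it.

**Step 9**
Reactants: 11 (1S)-1-[(1S,2S,5R)-2-formyl-5-hydroxy-2-methyl-5-(propan-2-yl)cyclopentyl]-3-methylbut-3-en-1-yl 4-methoxybenzoate
Product: 12 (1S)-1-[(1S,2S,5R)-5-hydroxy-2-[(1R)-1-hydroxyprop-2-en-1-yl]-2-methyl-5-(propan-2-yl)cyclopentyl]-3-methylbut-3-en-1-yl 4-methoxybenzoate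
Conditions: (CH2=CH)2Zn (3 equiv), (+)-MIB [(2R)-3-exo-morpholinoisoborneol, 20 mol %], toluene, 0 °C; aq. NH4Cl
Reagents that add atoms: divinylzinc, C=C[Zn]C=C
Why: Amino-alcohol-catalysed vinylzinc addition (Noyori–Oppolzer type) delivers vinyl to the Re face of the neopentyl aldehyde under catalyst control to give (10R), and the organozinc does not attack the anisoate.

**Step 10**
Reactants: 12 (1S)-1-[(1S,2S,5R)-5-hydroxy-2-[(1R)-1-hydroxyprop-2-en-1-yl]-2-methyl-5-(propan-2-yl)cyclopentyl]-3-methylbut-3-en-1-yl 4-methoxybenzoate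
Product: 13 (3R,3aS,4S,8R,8aS)-3,8-dihydroxy-6,8a-dimethyl-3-(propan-2-yl)-1,2,3,3a,4,5,8,8a-octahydroazulen-4-yl 4-methoxybenzoate
Conditions: second-generation Grubbs catalyst (5 mol %), CH2Cl2 (5 mM), 40 °C
Reagents that add atoms: none
Why: Ring-closing metathesis of the vinyl carbinol with the methallyl group forms the trisubstituted C8=C9 alkene and the trans-fused seven-membered ring with loss of ethylene, and no stereocentre is involved.

**Compound list**
1 | ethyl (E)-3-methyl-4-oxobut-2-enoate | CCOC(=O)/C=C(\C)C=O | starting material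
2 | ethyl (E)-4,4-diethoxy-3-methylbut-2-enoate | CCOC(=O)/C=C(\C)C(OCC)OCC | intermediate
3 | (E)-4,4-diethoxy-3-methylbut-2-en-1-ol | OC/C=C(\C)C(OCC)OCC | intermediate
4 | (E)-4,4-diethoxy-3-methylbut-2-enal | O=C/C=C(\C)C(OCC)OCC | intermediate
5 | 4-methylpent-1-en-3-one | C=CC(=O)C(C)C | starting material
6 | (1R,2S,5R)-2-(diethoxymethyl)-2-methyl-5-(propan-2-yl)-6-oxabicyclo[3.2.0]heptan-7-one | CCOC(OCC)[C@@]3(C)CC[C@]1(C(C)C)OC(=O)[C@@H]13 | intermediate
7 | (1R,2S,3S)-3-(diethoxymethyl)-2-(hydroxymethyl)-3-methyl-1-(propan-2-yl)cyclopentan-1-ol | CCOC(OCC)[C@@]1(C)CC[C@@](O)(C(C)C)[C@@H]1CO | intermediate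
8 | (1R,2S,5R)-2-(diethoxymethyl)-5-hydroxy-2-methyl-5-(propan-2-yl)cyclopentane-1-carbaldehyde | CCOC(OCC)[C@@]1(C)CC[C@@](O)(C(C)C)[C@@H]1C=O | intermediate
9 | (1R,2S,3S)-3-(diethoxymethyl)-2-[(1S)-1-hydroxy-3-methylbut-3-en-1-yl]-3-methyl-1-(propan-2-yl)cyclopentan-1-ol | CCOC(OCC)[C@@]1(C)CC[C@@](O)(C(C)C)[C@@H]1[C@H](CC(C)=C)O | intermediate
10 | (1S)-1-[(1S,2S,5R)-2-(diethoxymethyl)-5-hydroxy-2-methyl-5-(propan-2-yl)cyclopentyl]-3-methylbut-3-en-1-yl 4-methoxybenzoate | CCOC(OCC)[C@@]1(C)CC[C@@](O)(C(C)C)[C@@H]1[C@H](CC(C)=C)OC(=O)c1ccc(OC)cc1 | intermediate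
11 | (1S)-1-[(1S,2S,5R)-2-formyl-5-hydroxy-2-methyl-5-(propan-2-yl)cyclopentyl]-3-methylbut-3-en-1-yl 4-methoxybenzoate | O=C[C@@]1(C)CC[C@@](O)(C(C)C)[C@@H]1[C@H](CC(C)=C)OC(=O)c1ccc(OC)cc1 | intermediate
12 | (1S)-1-[(1S,2S,5R)-5-hydroxy-2-[(1R)-1-hydroxyprop-2-en-1-yl]-2-methyl-5-(propan-2-yl)cyclopentyl]-3-methylbut-3-en-1-yl 4-methoxybenzoate | C=C[C@@H](O)[C@@]1(C)CC[C@@](O)(C(C)C)[C@@H]1[C@H](CC(C)=C)OC(=O)c1ccc(OC)cc1 | intermediate
13 | (3R,3aS,4S,8R,8aS)-3,8-dihydroxy-6,8a-dimethyl-3-(propan-2-yl)-1,2,3,3a,4,5,8,8a-octahydroazulen-4-yl 4-methoxybenzoate | COc1ccc(C(=O)O[C@H]2CC(C)=C[C@@H](O)[C@@]3(C)CC[C@@](O)(C(C)C)[C@H]23)cc1 | target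

**Step count and risks**
Total step count: 10. Longest linear sequence: 10 steps (1 → 13); compound 5 enters at step 4.

Step 4 is the most likely to fail. A β,β-disubstituted enal is a sluggish homoenolate precursor, and the carbene can instead add to or polymerise the vinyl ketone. Stetter acylation or loss of ethoxide from the γ-acetal may compete, and the C1/C5 diastereoselectivity and the enantioselectivity are untested. The fallback builds the quaternary centre by enamine catalysis and closes both rings by an ammonium-enolate aldol-lactonisation, setting out from 1 and 5 and returning at 6. Hydrogenation of 1 (H2, Pd/C, EtOAc) gives ethyl 3-methyl-4-oxobutanoate F1. A 9-amino-9-deoxy-epi-cinchona primary amine salt then catalyses the Michael addition of F1 to 5 and gives ethyl (3S)-3-formyl-3,7-dimethyl-6-oxooctanoate F2. HC(OEt)3 in EtOH with catalytic acid protects only the aldehyde, giving ethyl (3S)-3-(diethoxymethyl)-3,7-dimethyl-6-oxooctanoate F3. LiOH gives (3S)-3-(diethoxymethyl)-3,7-dimethyl-6-oxooctanoic acid F4. Activation of F4 with 2-chloro-1-methylpyridinium iodide, a chiral isothiourea and iPr2NEt gives the cis-fused β-lactone 6.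

Step 7 is the second risk. The aldehyde is flanked by two fully substituted carbons, the free tertiary hydroxyl consumes allylborane, and 8 can retro-aldolise or epimerise if handled for long. The fallback sets out from 6, returns at 9 and makes C6–C7 by acylation and C6–H by catalyst-controlled reduction. MeNH(OMe)·HCl with iPrMgCl opens the lactone to (1R,2S,5R)-2-(diethoxymethyl)-5-hydroxy-N-methoxy-N,2-dimethyl-5-(propan-2-yl)cyclopentane-1-carboxamide F5. CH2=C(CH3)CH2MgCl at −78 °C gives 1-[(1R,2S,5R)-2-(diethoxymethyl)-5-hydroxy-2-methyl-5-(propan-2-yl)cyclopentyl]-3-methylbut-3-en-1-one F6. (R)-2-Methyl-CBS-oxazaborolidine with BH3·SMe2 reduces F6 to 9.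

Step 9 is the third risk. The aldehyde sits on a quaternary stereocentre whose own facial bias is small and may oppose the catalyst, and the hindered carbonyl may react slowly with the zinc reagent. The fallback sets out from 11, returns at 12 and sets C10 by reduction instead of addition. CH2=CHMgBr with CeCl3 at −78 °C gives 12 together with its (10S)-epimer (1S)-1-[(1S,2S,5R)-5-hydroxy-2-[(1S)-1-hydroxyprop-2-en-1-yl]-2-methyl-5-(propan-2-yl)cyclopentyl]-3-methylbut-3-en-1-yl 4-methoxybenzoate F7. Dess–Martin periodinane converts the mixture into (1S)-1-[(1S,2S,5R)-5-hydroxy-2-methyl-5-(propan-2-yl)-2-(prop-2-enoyl)cyclopentyl]-3-methylbut-3-en-1-yl 4-methoxybenzoate F8. (S)-2-Methyl-CBS-oxazaborolidine with catecholborane reduces F8 to 12, the tertiary-alkyl group acting as the large substituent.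

**Further compounds**
F1 | step 4 | ethyl 3-methyl-4-oxobutanoate (racemic) | CCOC(=O)CC(C)C=O
F2 | step 4 | ethyl (3S)-3-formyl-3,7-dimethyl-6-oxooctanoate | O=C[C@@](C)(CCC(=O)C(C)C)CC(=O)OCC
F3 | step 4 | ethyl (3S)-3-(diethoxymethyl)-3,7-dimethyl-6-oxooctanoate | CCOC(OCC)[C@@](C)(CCC(=O)C(C)C)CC(=O)OCC
F4 | step 4 | (3S)-3-(diethoxymethyl)-3,7-dimethyl-6-oxooctanoic acid | CCOC(OCC)[C@@](C)(CCC(=O)C(C)C)CC(=O)O
F5 | step 7 | (1R,2S,5R)-2-(diethoxymethyl)-5-hydroxy-N-methoxy-N,2-dimethyl-5-(propan-2-yl)cyclopentane-1-carboxamide | CCOC(OCC)[C@@]1(C)CC[C@@](O)(C(C)C)[C@@H]1C(=O)N(C)OC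
F6 | step 7 | 1-[(1R,2S,5R)-2-(diethoxymethyl)-5-hydroxy-2-methyl-5-(propan-2-yl)cyclopentyl]-3-methylbut-3-en-1-one | CCOC(OCC)[C@@]1(C)CC[C@@](O)(C(C)C)[C@@H]1C(=O)CC(C)=C
F7 | step 9 | (1S)-1-[(1S,2S,5R)-5-hydroxy-2-[(1S)-1-hydroxyprop-2-en-1-yl]-2-methyl-5-(propan-2-yl)cyclopentyl]-3-methylbut-3-en-1-yl 4-methoxybenzoate | C=C[C@H](O)[C@@]1(C)CC[C@@](O)(C(C)C)[C@@H]1[C@H](CC(C)=C)OC(=O)c1ccc(OC)cc1
F8 | step 9 | (1S)-1-[(1S,2S,5R)-5-hydroxy-2-methyl-5-(propan-2-yl)-2-(prop-2-enoyl)cyclopentyl]-3-methylbut-3-en-1-yl 4-methoxybenzoate | C=CC(=O)[C@@]1(C)CC[C@@](O)(C(C)C)[C@@H]1[C@H](CC(C)=C)OC(=O)c1ccc(OC)cc1
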